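Assumption: the target is taken as the achiral, centrosymmetric diastereomer that its four descriptors encode. Ring carbons are numbered C1 to C4 with the aroyl groups on C1 and C3; the substituents on C1 and C4 lie on one face (α) and those on C2 and C3 on the other (β), written (1α,2β,3β,4α).

## Structural features

The target is one cyclobutane (ring A) with a 2,4-dihydroxybenzoyl group on each of C1 and C3 and a phenyl ring on each of C2 and C4, the head-to-tail pattern of a chalcone dimer. All four ring carbons are contiguous stereocentres: C1/C2 and C3/C4 are trans, C2/C3 and C4/C1 are cis, so each aroyl group is cis to one phenyl neighbour and trans to the other. The molecule has a centre of inversion and is achiral, so only relative configuration has to be controlled. The fragile points are the enolisable positions C1 and C3 (a single epimerisation would put both aroyl groups on one face), the strained ring with a phenyl and an acyl group on every pair of neighbouring carbons (open to acid- or heat-induced cleavage), and the free resorcinol hydroxyls, which are best unmasked last. The real difficulty is to obtain the head-to-tail constitution and the cis,trans,cis configuration together without relying on the outcome of a [2+2] dimerisation. The feature used here is that C1 to C4 each bear one sp2 carbon, two carbonyl carbons and two phenyl ipso carbons, and that these four carbons map onto the four carboxyl carbons of commercial cis,trans,cis-cyclobutane-1,2,3,4-tetracarboxylic dianhydride, which already has the required configuration. The C1 and C3 carboxyl carbons are kept as carbonyl carbons, and six-membered rings are grown on the C2 and C4 carboxyl carbons and aromatised later.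

## Logic of the disconnections

14 to 13. The four phenolic O–H groups are traced back to O–CH3 groups. This removes acidic, oxidisable and metal-binding phenols from all earlier steps and allows the aryl unit to be carried as an organolithium. The forward step must cleave four aryl methyl ethers without enolising C1/C3 or opening ring A.

13 to 10 and 12. The two aryl–carbonyl C–C bonds are cut. 13 then falls into 10, which holds ring A with all four stereocentres and both carbonyl carbons at the amide level, and two molecules of 12. The forward step must stop at the ketone and must not deprotonate C1/C3; the chelating N-methoxy-N-methylamide groups of 10 are chosen for this.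

12 to 11. The C–Li bond is traced to the C–Br bond of commercial 11. The forward halogen–metal exchange must be complete before 10 is added, so that no alkyllithium is left to attack the amide.

10 to 9. The two amide C–N bonds are exchanged for ester C–O bonds. The gain is a plain diester that tolerates the oxidative aromatisation before it. The forward step is an aminolysis of a hindered ester that must not epimerise C1/C3.

9 to 8. No skeletal bond is cut; two H2 are added back to each phenyl ring. A phenyl ring cannot be attached to a carboxyl carbon directly, but a six-membered carbocycle can, so the arenes are traced to cyclohexene rings. The forward dehydrogenation must not pass through a cation on the carbon attached to ring A and must leave the tertiary C–H bonds of C2 and C4 alone.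

8 to 7. Each ring C=C is traced to a tertiary C–OH and a neighbouring ring C–H. The gain is that the ring carbon attached to C2 or C4 becomes a carbinol carbon, the retron of a double organometallic addition. The forward dehydration must proceed into the six-membered ring and without ionisation.

7 to 6. The two ester O–CH3 bonds are cut. The C1/C3 carboxyls must be anionic and inert while the rings are built, but neutral and non-nucleophilic during dehydration and dehydrogenation. Each tertiary alcohol of 6 is cis to a carboxyl group, so the forward esterification must alkylate the carboxylate oxygen; any activation of the acyl carbon would close a γ-lactone.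

6 to 2 and 4. Four C–C bonds are cut, from each carbinol carbon to its two ring CH2 neighbours. Each carbinol carbon returns to the ester oxidation level, and the five-carbon remainder is a 1,5-dinucleophile, so two molecules of 4 are needed for one molecule of 2. Both carbocycles vanish, leaving 2, in which all four ring substituents are carboxyl groups differentiated two and two. The forward step needs the C2/C4 esters to react while the C1/C3 carboxyls do not, and each ester to take both ends of one molecule of 4. For this 2 is first converted into 5, which is then added to an excess of 4.

2 to 1. Two ester C–O bonds are cut, which closes the two anhydride rings of 1. The gain is a commercial compound that already carries the whole relative configuration. The ring opening gives two constitutional isomers, so centrosymmetric 2 must be separated; this separation settles the head-to-tail placement before any C–C bond is formed.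

4 to 3. The two C–Mg bonds are traced to the C–Br bonds of commercial 3. The forward step must avoid coupling of the halide with the reagent already formed.

## Other disconnections considered

Alternative 1: The cut is at the two C–phenyl bonds, C2–Ph and C4–Ph. The forward key step would be a double amide-directed C(sp3)–H arylation: trans-N1,N3-di(quinolin-8-yl)cyclobutane-1,3-dicarboxamide A1 and iodobenzene A2 under Pd(OAc)2 and AgOAc would give the diphenyl diamide A3 through five-membered palladacycles, each phenyl entering cis to the amide that directs it.
- In its favour: the phenyl rings arrive complete, with no ring growth and no aromatisation; the cis relation of each phenyl to one carbonyl group is what directed palladation delivers; A3 is about three steps from simple materials. On step economy and convergence it is the better plan.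
- Against it here: both methylene carbons are β to both amides. After the first arylation, the second can be steered by the other amide (giving centrosymmetric A3) or by the same amide at the opposite methylene (giving the isomer with both phenyl groups on one face). Nothing in A1 enforces the first outcome.
- Two aminoquinoline amides on hindered, epimerisable carbons must then be exchanged, typically by an activation and a cleavage step, before the route could join at 9 or 10, which returns part of the saving.
- Comparison: on structure the chosen plan is safer because it never forms a bond at a ring stereocentre. On mechanism both rest on known reaction types, and the two are equal in needing no photochemistry. On step count the alternative is better.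

Alternative 2: The cut is at the ring-to-carbonyl bonds C1–C(O) and C3–C(O). (1α,2β,3β,4α)-2,4-Diphenylcyclobutane-1,3-dicarboxylic acid A4 would be converted into its bis(N-hydroxyphthalimide) ester A5 and coupled twice with 2,4-dimethoxybenzoyl chloride A6 under NiBr2(dme), 4,4'-di-tert-butyl-2,2'-bipyridine and zinc. Single-electron reduction of each ester releases CO2 and a cyclobutyl radical, which a nickel acyl species captures to give the tetramethyl ether A7, identical with 13.
- In its favour: two steps from A4 to 13, no organolithium and no amide stage. From the diacid level onward it is shorter than 9 to 10 to 13 and is the better plan on that stretch.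
- A4 is the head-to-tail photodimer of cinnamic acid and should be reachable in one solid-state irradiation. That would make the alternative far shorter overall, at the price of the photochemistry that the chosen plan does without.
- Against it here: C1 and C3 become planar radicals, so the configuration at the two centres that distinguish the target from its epimer is erased and must be re-set during C–C bond formation. The flanking phenyl groups lie on opposite faces and offset each other, so facial preference rests only on the remote 1,3-substituent and on ring pucker; a clean return to the trans-1,3 arrangement cannot be assumed.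
- A radical at C1 also has two strained β C–C bonds whose cleavage would give a styrene and a carbonyl-stabilised radical, a ring-opening channel absent from polar chemistry.
- Comparison: on structure and mechanism the chosen addition, which leaves C1 and C3 tetrahedral throughout, is safer. On step economy the alternative is better.

Alternative 3: The cut is at the two aryl–carbonyl bonds, with an extra C–Cl bond formed on each arene. The diacid dichloride A8, the acid chloride of A4, would react twice with 3,5-dimethoxybenzyne A10, released from 3,5-dimethoxy-2-(trimethylsilyl)phenyl triflate A9 by KF and 18-crown-6. Chloride adds to the aryne carbon remote from the neighbouring methoxy group and the aryl anion next to that methoxy group takes the acyl carbon, giving the bis(6-chloro-2,4-dimethoxyphenyl) diketone A11.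
- In its favour: no organometallic reagent and no amide intermediate; the inductive control of aryne regiochemistry places the methoxy groups where the target needs its hydroxyls. In forming no bond at a ring stereocentre it is the equal of the chosen plan.
- Against it here: A11 carries two chlorine atoms that the target lacks, so a reductive dechlorination must be added. The ketone is flanked by two ortho substituents and must form twice. An acid chloride with a hydrogen on C1/C3 can lose HCl to a ketene under fluoride and aryl-anion conditions and so lose configuration. A9 needs several steps, whereas 11 is commercial.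
- Comparison: on structure the two are equal. On mechanism the aryne route is less direct than addition of 12 to 10. On step economy it is no shorter once A9 and the dechlorination are counted.

Key step: step 3

## Route

Step 1
Reactants: 1 cis,trans,cis-cyclobutane-1,2,3,4-tetracarboxylic 1,2:3,4-dianhydride
Product: 2 (1α,2β,3β,4α)-2,4-bis(methoxycarbonyl)cyclobutane-1,3-dicarboxylic acid
Conditions: MeOH, 65 °C; concentrate; crystallise from EtOAc
Reagents that add atoms: methanol (two molecules), CO.CO
Why: Alcoholysis of a cyclic anhydride: one molecule of methanol attacks one carbonyl of each anhydride ring and leaves an ester and an acid on neighbouring cis carbons without touching any ring bond, so the configuration of 1 is carried over. The two rings open independently, so a second constitutional isomer with the acids on adjacent carbons accompanies 2; the centrosymmetric, more symmetrical 2 is expected to be the less soluble and is taken by crystallisation, which fixes the head-to-tail placement.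

Step 2
Reactants: 3 1,5-dibromopentane
Product: 4 pentane-1,5-diylbis(magnesium bromide)
Conditions: Mg turnings (excess, I2-activated), THF, slow addition, 25–40 °C; titrate
Reagents that add atoms: magnesium (two atoms), [Mg].[Mg]
Why: Grignard formation by insertion of magnesium into both C–Br bonds; slow addition of dilute 3 to excess metal keeps the halide concentration low and limits Wurtz coupling, and five-carbon di-Grignard reagents of this kind are stable in THF.

Step 3
Reactants: 2 (1α,2β,3β,4α)-2,4-bis(methoxycarbonyl)cyclobutane-1,3-dicarboxylic acid, 4 pentane-1,5-diylbis(magnesium bromide)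
Product: 6 (1α,2β,3β,4α)-2,4-bis(1-hydroxycyclohexyl)cyclobutane-1,3-dicarboxylic acid, via bis(chloromagnesium) 2,4-bis(methoxycarbonyl)cyclobutane-1,3-dicarboxylate 5 (not isolated)
Conditions: 2, t-BuMgCl (2.0 equiv), THF, −40 °C; cannulate into 4 (2.6 equiv), THF, 0 → 25 °C; aq. NH4Cl, then citric acid to pH 4 at 0 °C, EtOAc
Reagents that add atoms: pentane-1,5-diylbis(magnesium bromide) (second molecule of 4), Br[Mg]CCCCC[Mg]Br
Why: Two molecules of 4 are consumed per molecule of 2: one C–MgBr end of 4 adds to a methyl ester of 5 and methoxide leaves, giving a ketone that carries the second C–MgBr end five carbons away. That end adds to the ketone in a 6-exo-trig closure, and the same sequence at the second ester with the second molecule of 4 turns each former ester carbon into the carbinol carbon of a cyclohexanol ring (two rings, four C–C bonds; the ten carbons of 2 and twice the five of 4, less two molecules of methanol, give the eighteen of 6). The closest known reaction type is the annulation of esters with α,ω-di-Grignard reagents to 1-substituted cycloalkanols, run here beside magnesium carboxylates that Grignard reagents do not attack at this temperature. No stereocentre is created, because each carbinol carbon lies on a mirror plane of its own ring, and no bond to C1–C4 is made or broken, so the configuration of 1 is carried through. The selectivity needed is ester over carboxylate; it is secured by the negative charge of the carboxylates, formed beforehand with poorly nucleophilic t-BuMgCl so that 4 is not half-protonated to a chain-ending mono-Grignard reagent. Ring closure is favoured over bridging of two esters because the intramolecular addition to the more electrophilic ketone is fast and because 5 is added to an excess of 4. Addition to a methyl ester should outrun enolisation at C2/C4, and the α-hydrogens of the carboxylates at C1/C3 are too weakly acidic to be removed. Each tertiary alcohol of 6 sits cis to a carboxyl group, so 6 is set free cold at pH 4 and carried on at once, before it can close to the γ-lactone.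

Step 4
Reactants: 6 (1α,2β,3β,4α)-2,4-bis(1-hydroxycyclohexyl)cyclobutane-1,3-dicarboxylic acid
Product: 7 dimethyl (1α,2β,3β,4α)-2,4-bis(1-hydroxycyclohexyl)cyclobutane-1,3-dicarboxylate
Conditions: KHCO3 (3 equiv), MeI (4 equiv), DMF, 0 → 25 °C
Reagents that add atoms: iodomethane (two molecules), CI.CI
Why: Carboxylate O-alkylation (SN2 at iodomethane, once at each carboxylate): bicarbonate converts the acids of 6 into carboxylates at once, which cannot acylate the neighbouring alcohol, and the acyl carbons are never activated, so lactone closure is not triggered. Bicarbonate is too weak a base to form the tertiary alkoxide that would attack the new cis ester, and no ring stereocentre is involved.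

Step 5
Reactants: 7 dimethyl (1α,2β,3β,4α)-2,4-bis(1-hydroxycyclohexyl)cyclobutane-1,3-dicarboxylate
Product: 8 dimethyl (1α,2β,3β,4α)-2,4-di(cyclohex-1-en-1-yl)cyclobutane-1,3-dicarboxylate
Conditions: Burgess reagent (methyl N-(triethylammoniosulfonyl)carbamate, 3 equiv), toluene, 25 → 60 °C
Reagents that add atoms: none
Why: Burgess dehydration: each tertiary alcohol becomes a sulfamate ester whose carbamate nitrogen removes a β-hydrogen on the same side through a cyclic transition state, so the alkene forms without a free tertiary cation next to ring A and cyclobutylcarbinyl ring expansion is avoided. Each cyclohexane ring offers two unhindered CH2 groups, whereas the only other β-hydrogen is the crowded methine of C2 or C4, whose loss would place a tetrasubstituted double bond exocyclic to the four-membered ring; the endocyclic cyclohexene is therefore expected and C2/C4 keep their configuration.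

Step 6
Reactants: 8 dimethyl (1α,2β,3β,4α)-2,4-di(cyclohex-1-en-1-yl)cyclobutane-1,3-dicarboxylate
Product: 9 dimethyl (1α,2β,3β,4α)-2,4-diphenylcyclobutane-1,3-dicarboxylate
Conditions: Pd(OCOCF3)2 (10 mol %), sodium anthraquinone-2-sulfonate (20 mol %), MgSO4, PhCl, O2 (1 atm), 110 °C
Reagents that add atoms: none
Why: Palladium-catalysed aerobic dehydrogenation of a cyclohexene to an arene: divalent palladium cleaves an allylic ring C–H bond to a π-allyl complex, β-hydride elimination gives a cyclohexadiene, a second cycle gives the benzene ring, and O2 with the anthraquinone co-catalyst returns reduced palladium to the divalent state. No carbocation is involved, so ring A is not exposed to rearrangement, and the esters are inert; the secondary ring CH2 groups should be activated in preference to the hindered tertiary C–H bonds at C2/C4, which leaves the four stereocentres unchanged.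

Step 7
Reactants: 9 dimethyl (1α,2β,3β,4α)-2,4-diphenylcyclobutane-1,3-dicarboxylate
Product: 10 (1α,2β,3β,4α)-N1,N3-dimethoxy-N1,N3-dimethyl-2,4-diphenylcyclobutane-1,3-dicarboxamide
Conditions: MeNH(OMe)·HCl (6 equiv), i-PrMgCl (12 equiv), THF, −20 → 0 °C
Reagents that add atoms: N,O-dimethylhydroxylamine hydrochloride (two molecules), CNOC.Cl.CNOC.Cl
Why: Direct ester-to-amide exchange with the chloromagnesium amide of N,O-dimethylhydroxylamine (Weinreb amide formation from an ester, once at each ester): the magnesium amide is a good nucleophile but a weak base, the tetrahedral intermediate collapses with loss of methoxide, and working at or below 0 °C keeps enolisation at C1/C3 negligible.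

Step 8
Reactants: 10 (1α,2β,3β,4α)-N1,N3-dimethoxy-N1,N3-dimethyl-2,4-diphenylcyclobutane-1,3-dicarboxamide, 11 1-bromo-2,4-dimethoxybenzene
Product: 13 (1α,2β,3β,4α)-1,3-bis(2,4-dimethoxybenzoyl)-2,4-diphenylcyclobutane, via 2,4-dimethoxyphenyllithium 12 (not isolated)
Conditions: 11 (3.2 equiv), n-BuLi (3.0 equiv), THF, −78 °C; add 10, −78 → −20 °C; aq. NH4Cl at −20 °C
Reagents that add atoms: 1-bromo-2,4-dimethoxybenzene (second molecule of 11), COc1ccc(Br)c(OC)c1
Why: Bromine–lithium exchange on 11 gives 12, two molecules of which add once each to the two N-methoxy-N-methylamides (Weinreb ketone synthesis): the five-membered lithium chelate of the tetrahedral adduct persists until the cold aqueous quench, so no second addition occurs and the enolisable ketone is set free only under near-neutral conditions. The existing bonds at C1 and C3 are not broken, so the configuration is retained.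

Step 9
Reactants: 13 (1α,2β,3β,4α)-1,3-bis(2,4-dimethoxybenzoyl)-2,4-diphenylcyclobutane
Product: 14 (1α,2β,3β,4α)-1,3-bis(2,4-dihydroxybenzoyl)-2,4-diphenylcyclobutane
Conditions: BBr3 (10 equiv), CH2Cl2, −78 → 0 °C; MeOH, then H2O, 0 °C
Reagents that add atoms: none
Why: Lewis-acid cleavage of aryl methyl ethers: BBr3 coordinates each ether oxygen and bromide removes the methyl group as bromomethane; the ortho ethers go first through a six-membered boron chelate with the ketone, the para ethers follow on warming, and solvolysis of the aryl borates releases the four phenols of target 14. Low temperature and a cold quench are chosen so that enolisation at C1/C3 and opening of ring A do not compete.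

## Compound list

1 | cis,trans,cis-cyclobutane-1,2,3,4-tetracarboxylic 1,2:3,4-dianhydride (anhydride rings on opposite faces) | O=C1OC(=O)[C@@H]2[C@H]1[C@H]3C(=O)OC(=O)[C@@H]23 | starting material
2 | (1α,2β,3β,4α)-2,4-bis(methoxycarbonyl)cyclobutane-1,3-dicarboxylic acid (centrosymmetric) | O=C(O)[C@H]1[C@H](C(=O)OC)[C@H](C(=O)O)[C@H]1C(=O)OC | intermediate
3 | 1,5-dibromopentane | BrCCCCCBr | starting material
4 | pentane-1,5-diylbis(magnesium bromide) | Br[Mg]CCCCC[Mg]Br | intermediate
5 | bis(chloromagnesium) (1α,2β,3β,4α)-2,4-bis(methoxycarbonyl)cyclobutane-1,3-dicarboxylate (formed in the flask, not isolated) | O=C(O[Mg]Cl)[C@H]1[C@H](C(=O)OC)[C@H](C(=O)O[Mg]Cl)[C@H]1C(=O)OC | intermediate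
6 | (1α,2β,3β,4α)-2,4-bis(1-hydroxycyclohexyl)cyclobutane-1,3-dicarboxylic acid | O=C(O)[C@H]1[C@H](C2(O)CCCCC2)[C@H](C(=O)O)[C@H]1C1(O)CCCCC1 | intermediate
7 | dimethyl (1α,2β,3β,4α)-2,4-bis(1-hydroxycyclohexyl)cyclobutane-1,3-dicarboxylate | COC(=O)[C@H]1[C@H](C2(O)CCCCC2)[C@H](C(=O)OC)[C@H]1C1(O)CCCCC1 | intermediate
8 | dimethyl (1α,2β,3β,4α)-2,4-di(cyclohex-1-en-1-yl)cyclobutane-1,3-dicarboxylate | COC(=O)[C@H]1[C@H](C2=CCCCC2)[C@H](C(=O)OC)[C@H]1C1=CCCCC1 | intermediate
9 | dimethyl (1α,2β,3β,4α)-2,4-diphenylcyclobutane-1,3-dicarboxylate | COC(=O)[C@H]1[C@H](c2ccccc2)[C@H](C(=O)OC)[C@H]1c1ccccc1 | intermediate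
10 | (1α,2β,3β,4α)-N1,N3-dimethoxy-N1,N3-dimethyl-2,4-diphenylcyclobutane-1,3-dicarboxamide | CON(C)C(=O)[C@H]1[C@H](c2ccccc2)[C@H](C(=O)N(C)OC)[C@H]1c1ccccc1 | intermediate
11 | 1-bromo-2,4-dimethoxybenzene | COc1ccc(Br)c(OC)c1 | starting material
12 | 2,4-dimethoxyphenyllithium (formed in the flask, not isolated) | [Li]c1ccc(OC)cc1OC | intermediate
13 | (1α,2β,3β,4α)-1,3-bis(2,4-dimethoxybenzoyl)-2,4-diphenylcyclobutane | O=C(c1ccc(OC)cc1OC)[C@H]1[C@H](c2ccccc2)[C@H](C(=O)c2ccc(OC)cc2OC)[C@H]1c1ccccc1 | intermediate
14 | (1α,2β,3β,4α)-1,3-bis(2,4-dihydroxybenzoyl)-2,4-diphenylcyclobutane (CNP0398987.2) | O=C(c1ccc(O)cc1O)[C@H]1[C@H](c2ccccc2)[C@H](C(=O)c2ccc(O)cc2O)[C@H]1c1ccccc1 | target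

## Step count and least certain steps

Total step count: 9. Longest linear sequence: 8 steps (1, 3, 4, 5, 6, 7, 8, 9) from 1 to 14; step 2 prepares the di-Grignard reagent on a side branch.

Step 3 (key step). Two processes are most likely to interfere. The first is sluggish or unselective ester addition if 5 is sparingly soluble, so that bridging of two esters by one reagent molecule and enolisation at C2/C4 gain ground. The second is premature lactone closure while 6 is liberated, because each tertiary alcohol is cis to a carboxyl group. The fallback changes the electrophile to the anhydride itself, the known spiro-lactonisation of cyclic anhydrides with di-Grignard reagents; it sets out from 1 and 4 and returns at 7. 1 is added to 4 (2.2 equiv, THF, −40 → 25 °C) and worked up with acid; each anhydride ring takes both ends of one reagent molecule at one carbonyl and the hydroxy acid closes. This should give the centrosymmetric head-to-tail dispiro bis-γ-lactone F1 together with the head-to-head dispiro bis-γ-lactone F2, and F1 is separated by crystallisation. F1 is opened with NaOH (2.05 equiv, aqueous MeOH, 25 °C) and the solution is evaporated to disodium (1α,2β,3β,4α)-2,4-bis(1-hydroxycyclohexyl)cyclobutane-1,3-dicarboxylate F3, which is methylated with MeI in DMF to give 7. F1 is also what lactonised 6 becomes, so the same opening and alkylation recover material lost to lactone closure. The price is that the head-to-tail placement is then settled by a separation after the C–C bond formation.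

Step 6. The likely failure is palladation at the tertiary allylic C–H of C2/C4 instead of the ring CH2 groups, leading to loss of configuration or β-carbon cleavage of ring A, or stalling at the diene stage on the second ring. The fallback uses ionic functionalisation, elimination and quinone dehydrogenation; it sets out from 8 and returns at 9. 8 with Br2 (CH2Cl2, −78 °C) should give dimethyl (1α,2β,3β,4α)-2,4-bis(1,2-dibromocyclohexyl)cyclobutane-1,3-dicarboxylate F4, a mixture at the bromine-bearing carbons. DBU (toluene, 80 °C) then removes four HBr to give dimethyl (1α,2β,3β,4α)-2,4-di(cyclohexa-1,5-dien-1-yl)cyclobutane-1,3-dicarboxylate F5. DDQ (benzene, 25 °C) dehydrogenates F5 to 9; the cyclohexadienyl cation formed by hydride loss sheds a proton at once.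

Step 5. The likely failure is ionisation of the tertiary sulfamate running ahead of the internal proton transfer. That would allow ring expansion, capture of the ion pair by the cis ester carbonyl (lactone closure), or proton loss from C2/C4 with loss of that stereocentre. The fallback is a Chugaev elimination, a concerted thermal syn-elimination; it sets out from 6, replaces steps 4 and 5, and returns at 8. 6 is treated with NaH (4.4 equiv, THF/DMSO, 0 °C), then CS2, then excess MeI. The alkoxides are formed while the carboxyls are still carboxylates and cannot lactonise, and MeI both S-methylates and esterifies, giving dimethyl (1α,2β,3β,4α)-2,4-bis{1-[(methylsulfanyl)carbonothioyloxy]cyclohexyl}cyclobutane-1,3-dicarboxylate F6. Heating F6 in toluene at 90 °C should give 8.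

Step 8. The likely failure is proton abstraction at C1/C3, or attack at the N-methoxy group with loss of formaldehyde, by the basic aryllithium on the hindered amide, or reaction stopping after one addition. The fallback is a non-basic palladium-catalysed acylation; it sets out from 9 and returns at 13. 9 is saponified (LiOH, THF/H2O, then HCl) to (1α,2β,3β,4α)-2,4-diphenylcyclobutane-1,3-dicarboxylic acid F7, and (COCl)2 with catalytic DMF in CH2Cl2 gives (1α,2β,3β,4α)-2,4-diphenylcyclobutane-1,3-dicarbonyl dichloride F8. 12, made from 11 as in step 8, is transmetalated with ZnCl2 to (2,4-dimethoxyphenyl)zinc chloride F9, which couples with F8 under Pd(PPh3)4 (5 mol %, THF, 25 °C) to give 13. Zerovalent palladium inserts into the C(O)–Cl bond, followed by transmetalation and reductive elimination.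

Step 9. The likely failure is Lewis-acid-promoted enolisation at C1/C3 or opening of ring A in the boron-chelated ketone during the slower cleavage of the para ethers, or incomplete demethylation. The fallback changes the protecting group to benzyl, removed under neutral conditions; it sets out from 10 and returns at 14. Commercial 4-bromobenzene-1,3-diol F10 is benzylated (BnBr, K2CO3, DMF) to 2,4-bis(benzyloxy)-1-bromobenzene F11. n-BuLi (THF, −78 °C) gives 2,4-bis(benzyloxy)phenyllithium F12, which adds to 10 as in step 8 to give (1α,2β,3β,4α)-1,3-bis[2,4-bis(benzyloxy)benzoyl]-2,4-diphenylcyclobutane F13. H2 (1 atm) over Pd/C (10 wt %) in EtOAc at 25 °C then gives 14.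

## Further compounds

F1 | step 3 | head-to-tail dispiro bis-γ-lactone of 6 (each lactone joins the carbinol carbon on C2 or C4 to the cis carboxyl carbon on C3 or C1; centrosymmetric) | O=C1OC2(CCCCC2)[C@H]3[C@@H]1[C@H]4[C@@H]3C(=O)OC45CCCCC5
F2 | step 3 | head-to-head dispiro bis-γ-lactone (spiro carbons on adjacent ring carbons; racemate, one enantiomer drawn) | O=C1OC2(CCCCC2)[C@@H]3[C@H]1[C@H]4C(=O)OC5(CCCCC5)[C@@H]34
F3 | step 3 | disodium (1α,2β,3β,4α)-2,4-bis(1-hydroxycyclohexyl)cyclobutane-1,3-dicarboxylate | [Na+].[Na+].[O-]C(=O)[C@H]1[C@H](C2(O)CCCCC2)[C@H](C([O-])=O)[C@H]1C1(O)CCCCC1
F4 | step 6 | dimethyl (1α,2β,3β,4α)-2,4-bis(1,2-dibromocyclohexyl)cyclobutane-1,3-dicarboxylate (mixture at the CBr carbons) | COC(=O)[C@H]1[C@H](C2(Br)CCCCC2Br)[C@H](C(=O)OC)[C@H]1C1(Br)CCCCC1Br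
F5 | step 6 | dimethyl (1α,2β,3β,4α)-2,4-di(cyclohexa-1,5-dien-1-yl)cyclobutane-1,3-dicarboxylate | COC(=O)[C@H]1[C@H](C2=CCCC=C2)[C@H](C(=O)OC)[C@H]1C1=CCCC=C1
F6 | step 5 | dimethyl (1α,2β,3β,4α)-2,4-bis{1-[(methylsulfanyl)carbonothioyloxy]cyclohexyl}cyclobutane-1,3-dicarboxylate | COC(=O)[C@H]1[C@H](C2(OC(=S)SC)CCCCC2)[C@H](C(=O)OC)[C@H]1C1(OC(=S)SC)CCCCC1
F7 | step 8 | (1α,2β,3β,4α)-2,4-diphenylcyclobutane-1,3-dicarboxylic acid | O=C(O)[C@H]1[C@H](c2ccccc2)[C@H](C(=O)O)[C@H]1c1ccccc1
F8 | step 8 | (1α,2β,3β,4α)-2,4-diphenylcyclobutane-1,3-dicarbonyl dichloride | O=C(Cl)[C@H]1[C@H](c2ccccc2)[C@H](C(=O)Cl)[C@H]1c1ccccc1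
F9 | step 8 | (2,4-dimethoxyphenyl)zinc chloride | Cl[Zn]c1ccc(OC)cc1OC
F10 | step 9 | 4-bromobenzene-1,3-diol (purchased) | Oc1ccc(Br)c(O)c1
F11 | step 9 | 2,4-bis(benzyloxy)-1-bromobenzene | Brc1ccc(OCc2ccccc2)cc1OCc1ccccc1
F12 | step 9 | 2,4-bis(benzyloxy)phenyllithium | [Li]c1ccc(OCc2ccccc2)cc1OCc1ccccc1
F13 | step 9 | (1α,2β,3β,4α)-1,3-bis[2,4-bis(benzyloxy)benzoyl]-2,4-diphenylcyclobutane | O=C(c1ccc(OCc2ccccc2)cc1OCc1ccccc1)[C@H]1[C@H](c2ccccc2)[C@H](C(=O)c2ccc(OCc3ccccc3)cc2OCc2ccccc2)[C@H]1c1ccccc1
A1 | alternative 1 | trans-N1,N3-di(quinolin-8-yl)cyclobutane-1,3-dicarboxamide | O=C(Nc1cccc2cccnc12)[C@H]1C[C@H](C(=O)Nc2cccc3cccnc23)C1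
A2 | alternative 1 | iodobenzene | Ic1ccccc1
A3 | alternative 1 | (1α,2β,3β,4α)-N1,N3-di(quinolin-8-yl)-2,4-diphenylcyclobutane-1,3-dicarboxamide | O=C(Nc1cccc2cccnc12)[C@H]1[C@H](c2ccccc2)[C@H](C(=O)Nc2cccc3cccnc23)[C@H]1c1ccccc1
A4 | alternative 2 | (1α,2β,3β,4α)-2,4-diphenylcyclobutane-1,3-dicarboxylic acid | O=C(O)[C@H]1[C@H](c2ccccc2)[C@H](C(=O)O)[C@H]1c1ccccc1
A5 | alternative 2 | bis(1,3-dioxoisoindolin-2-yl) (1α,2β,3β,4α)-2,4-diphenylcyclobutane-1,3-dicarboxylate | O=C(ON1C(=O)c2ccccc2C1=O)[C@H]1[C@H](c2ccccc2)[C@H](C(=O)ON2C(=O)c3ccccc3C2=O)[C@H]1c1ccccc1
A6 | alternative 2 | 2,4-dimethoxybenzoyl chloride | COc1ccc(C(=O)Cl)c(OC)c1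
A7 | alternative 2 | (1α,2β,3β,4α)-1,3-bis(2,4-dimethoxybenzoyl)-2,4-diphenylcyclobutane (identical with 13) | O=C(c1ccc(OC)cc1OC)[C@H]1[C@H](c2ccccc2)[C@H](C(=O)c2ccc(OC)cc2OC)[C@H]1c1ccccc1
A8 | alternative 3 | (1α,2β,3β,4α)-2,4-diphenylcyclobutane-1,3-dicarbonyl dichloride | O=C(Cl)[C@H]1[C@H](c2ccccc2)[C@H](C(=O)Cl)[C@H]1c1ccccc1
A9 | alternative 3 | 3,5-dimethoxy-2-(trimethylsilyl)phenyl trifluoromethanesulfonate | COc1cc(OC)c([Si](C)(C)C)c(OS(=O)(=O)C(F)(F)F)c1
A10 | alternative 3 | 3,5-dimethoxybenzyne | COC1=CC(OC)=CC#C1
A11 | alternative 3 | (1α,2β,3β,4α)-1,3-bis(6-chloro-2,4-dimethoxybenzoyl)-2,4-diphenylcyclobutane | O=C(c1c(Cl)cc(OC)cc1OC)[C@H]1[C@H](c2ccccc2)[C@H](C(=O)c2c(Cl)cc(OC)cc2OC)[C@H]1c1ccccc1
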